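**Plan**
Cuts: ring C (pyranone) at O1–C2, C2–C3 and C4–C4a, giving benzoyl chloride (ring B + C2), acetic anhydride (C3, C4) and a 2-aryl-N-methylpiperidine. N–CH3 goes back to a Boc carbonyl, ring D (piperidine) is cut at C2'–C3', and C2'–N1' goes back to an aldehyde plus 4-aminobutan-1-ol.
Enabling feature: C2' of ring D is bonded to both C8 of ring A and N1'. In the acyclic N-Boc benzylamine it is therefore a benzylic, carbamate-activated CH2 with two enantiotopic protons, and once lithiated it attacks C3', the chloride-bearing end of the N-butyl chain.
Symmetry: before ring C exists, ring A is a 4-methoxy-2,6-dioxygenated aryl group with two equivalent free positions, so the later C-acetylation has no regiochemical choice.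
Forward order: ring A is bought as 2,4,6-trihydroxybenzaldehyde (CHO carbon = C2'), ring D closes in the lithiation–cyclisation, and ring C closes last, with ring B arriving in the benzoyl unit.
Stereochemistry: the only stereocentre, C2' (R), comes from enantioselective deprotonation by s-BuLi/(+)-sparteine. Later steps leave its four bonds intact and are run cold or on the N-protonated, acyl-deactivated ring.
Design: the ortho oxygens travel as isopropyl ethers (inert to s-BuLi, no O→C silyl shift possible, removable beside OMe). The chloride is made from the alcohol after N-Boc protection, because free 4-chlorobutylamines close to pyrrolidines.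

Key step: step 5

Assumption: the sense of deprotonation is taken from the N-Boc-N-(ω-chloroalkyl)benzylamine series ((−)-sparteine gives S, so (+)-sparteine gives R; the CIP order N > aryl > CH2 > H is the same), and organolithium 10 is drawn S, that is for ring closure with inversion at carbon; if the 2,6-dialkoxy pattern reverses the sense, the other sparteine enantiomer is used.

Step 1
Reactants: 1 2,4,6-trihydroxybenzaldehyde
Product: 2 2,6-dihydroxy-4-methoxybenzaldehyde
Conditions: Me2SO4 (1.0 equiv), K2CO3 (1.0 equiv), acetone, rt
Reagents that add atoms: dimethyl sulfate, COS(=O)(=O)OC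
Why: Williamson-type O-methylation under acidity control: the 4-OH, para to the formyl group, is the most acidic hydroxyl and the only one neither hydrogen-bonded to nor crowded by the carbonyl, so one equivalent each of base and of the hard electrophile Me2SO4 should etherify it first and avoid C-methylation.

Step 2
Reactants: 2 2,6-dihydroxy-4-methoxybenzaldehyde
Product: 3 2,6-diisopropoxy-4-methoxybenzaldehyde
Conditions: 2-bromopropane (4 equiv), K2CO3, DMF, 70 °C
Reagents that add atoms: 2-bromopropane, CC(C)Br
Why: Williamson ether synthesis with excess secondary bromide in warm DMF alkylates both ortho phenols, and isopropyl ethers are chosen because they tolerate s-BuLi and LiAlH4, cannot migrate to a neighbouring carbanion as a silyl group can, and are later cleaved by BCl3 beside a methyl ether.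

Step 3
Reactants: 3 2,6-diisopropoxy-4-methoxybenzaldehyde; 4 4-aminobutan-1-ol; 5 di-tert-butyl dicarbonate
Product: 8 tert-butyl N-[(2,6-diisopropoxy-4-methoxyphenyl)methyl]-N-(4-hydroxybutyl)carbamate, via imine 6 (not isolated), via secondary amine 7 (not isolated)
Conditions: 4, MeOH, rt; NaBH4, 0 °C; then Boc2O, rt
Reagents that add atoms: 4-aminobutan-1-ol (4), NCCCCO; di-tert-butyl dicarbonate (5), CC(C)(C)OC(=O)OC(=O)OC(C)(C)C
Why: Stepwise reductive amination (imine condensation, borohydride reduction) followed by chemoselective N-acylation of the secondary amine in preference to the primary alcohol; the amino alcohol replaces a 4-chlorobutylamine because the latter, and any N-benzyl derivative of it, would close to a pyrrolidine by 5-exo-tet N-alkylation before the nitrogen could be protected.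

Step 4
Reactants: 8 tert-butyl N-[(2,6-diisopropoxy-4-methoxyphenyl)methyl]-N-(4-hydroxybutyl)carbamate
Product: 9 tert-butyl N-(4-chlorobutyl)-N-[(2,6-diisopropoxy-4-methoxyphenyl)methyl]carbamate
Conditions: PPh3, CCl4 (2 equiv), CH2Cl2, 0 °C to rt
Reagents that add atoms: tetrachloromethane, ClC(Cl)(Cl)Cl
Why: Appel reaction: chloride displaces the alkoxyphosphonium ion at the primary carbon by SN2 under neutral conditions, which spares the acid-labile trialkoxybenzyl carbamate, whose acylated nitrogen can no longer attack the new C–Cl bond.

Step 5
Reactants: 9 tert-butyl N-(4-chlorobutyl)-N-[(2,6-diisopropoxy-4-methoxyphenyl)methyl]carbamate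
Product: 11 tert-butyl (2R)-2-(2,6-diisopropoxy-4-methoxyphenyl)piperidine-1-carboxylate, via benzylic organolithium 10 (not isolated)
Conditions: s-BuLi (1.3 equiv), (+)-sparteine (1.3 equiv), toluene, −78 °C, then slowly to −40 °C; MeOH quench
Reagents that add atoms: none
Why: The Boc carbonyl binds the s-BuLi·(+)-sparteine complex and delivers it to the adjacent ArCH2 group (complex-induced proximity), so one of the two enantiotopic C2' protons is removed to give the dipole-stabilised, carbonyl-chelated benzylic organolithium 10. Its carbanionic carbon then displaces the chloride at the end of the N-butyl chain in an intramolecular SN2 reaction, a 6-exo-tet closure that forms C2'–C3' and ring D. The closest known reaction type is the sparteine-mediated asymmetric lithiation–cyclisation of N-Boc-N-(ω-chloroalkyl)benzylamines and -allylamines to 2-substituted N-Boc-pyrrolidines and -piperidines. C2' is controlled by the chiral diamine in the deprotonation, provided 10 keeps its configuration until it cyclises, which the non-polar solvent and low temperature favour. The step needs benzylic rather than aryl lithiation and no attack of the base on the chloride: both ring positions ortho to the CH2N group carry oxygen, the two remaining aryl C–H bonds lie far from the Boc-bound base and next to a branched isopropoxy group, and a primary chloride does not undergo halogen–lithium exchange at −78 °C. Alkyl rather than silyl ethers on the ortho oxygens exclude a 1,4 O→C silyl shift to the carbanion.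

Step 6
Reactants: 11 tert-butyl (2R)-2-(2,6-diisopropoxy-4-methoxyphenyl)piperidine-1-carboxylate
Product: 12 (2R)-2-(2,6-diisopropoxy-4-methoxyphenyl)-1-methylpiperidine
Conditions: LiAlH4, THF, reflux
Reagents that add atoms: none
Why: Reduction of a carbamate to an N-methylamine by LiAlH4 (hydride addition, loss of tert-butoxide, reduction of the resulting formamide/iminium stage) turns the directing group into the N–CH3 of the target without touching any bond at C2', so the R configuration is kept.

Step 7
Reactants: 12 (2R)-2-(2,6-diisopropoxy-4-methoxyphenyl)-1-methylpiperidine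
Product: 13 5-methoxy-2-[(2R)-1-methylpiperidin-2-yl]benzene-1,3-diol
Conditions: BCl3 (4 equiv), CH2Cl2, −78 to 0 °C; aq. NaHCO3
Reagents that add atoms: none
Why: Lewis-acid cleavage of aryl alkyl ethers: after the first equivalent of BCl3 is tied up at nitrogen, the secondary isopropyl groups leave by a cation-like pathway at temperatures at which an unchelated aryl methyl ether is inert, and the cold, short exposure should keep the C2'–N bond closed.

Step 8
Reactants: 13 5-methoxy-2-[(2R)-1-methylpiperidin-2-yl]benzene-1,3-diol; 14 acetic anhydride
Product: 15 1-{2,4-dihydroxy-6-methoxy-3-[(2R)-1-methylpiperidin-2-yl]phenyl}ethan-1-one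
Conditions: Ac2O (1.2 equiv), BF3·OEt2 (5 equiv), CH2Cl2, 0 °C to rt; then MeOH, aq. Na2CO3, rt
Reagents that add atoms: acetic anhydride (14), CC(=O)OC(C)=O
Why: Friedel–Crafts C-acetylation of an activated resorcinol (direct, or by O-acetylation and Fries-type shift), a reaction known for piperidinyl-substituted phloroglucinol ethers: the two free ring positions are interconverted by rotation about the aryl–C2' bond so only one C-acetyl product can form, the boron chelate between the new ketone and the adjacent OH shields the neighbouring OMe and deactivates the ring to a second acylation, and BF3 on nitrogen blocks N-acylation.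

Step 9
Reactants: 15 1-{2,4-dihydroxy-6-methoxy-3-[(2R)-1-methylpiperidin-2-yl]phenyl}ethan-1-one; 16 benzoyl chloride
Product: 18 1-{2,4-dihydroxy-6-methoxy-3-[(2R)-1-methylpiperidin-2-yl]phenyl}-3-phenylpropane-1,3-dione, via trilithium enolate 17 (not isolated)
Conditions: LiN(SiMe3)2 (4.5 equiv), THF, −78 to −10 °C; 16 (1.0 equiv), −78 °C to rt; aq. NH4Cl
Reagents that add atoms: benzoyl chloride (16), O=C(Cl)c1ccccc1
Why: Crossed Claisen-type C-benzoylation of a preformed lithium enolate: with both phenols parked as poorly nucleophilic lithium phenoxides the enolate carbon should take up the single equivalent of acid chloride, the fourth equivalent of base stores the product as its diketonate, and any 2-O-benzoate formed would be carried to the same diketone by a Baker–Venkataraman acyl shift.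

Step 10
Reactants: 18 1-{2,4-dihydroxy-6-methoxy-3-[(2R)-1-methylpiperidin-2-yl]phenyl}-3-phenylpropane-1,3-dione
Product: 19 7-hydroxy-5-methoxy-8-[(2R)-1-methylpiperidin-2-yl]-2-phenyl-4H-chromen-4-one (target)
Conditions: conc. HCl, AcOH, 50 °C; aq. NaHCO3 to pH 8
Reagents that add atoms: none
Why: Acid-catalysed cyclodehydration of an o-hydroxyaryl 1,3-diketone (closing stage of the Baker–Venkataraman flavone synthesis): only the OH lying between the acyl group and ring D can reach the benzoyl carbonyl (six-membered hemiketal, then loss of water), which fixes ring D at C8, OH at C7 and OMe at C5, while N-protonation on an acyl-deactivated ring at moderate temperature should keep C2' from ionising.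

**Compound list**
1 | 2,4,6-trihydroxybenzaldehyde | O=Cc1c(O)cc(O)cc1O | starting material
2 | 2,6-dihydroxy-4-methoxybenzaldehyde | COc1cc(O)c(C=O)c(O)c1 | intermediate
3 | 2,6-diisopropoxy-4-methoxybenzaldehyde | COc1cc(OC(C)C)c(C=O)c(OC(C)C)c1 | intermediate
4 | 4-aminobutan-1-ol | NCCCCO | starting material
5 | di-tert-butyl dicarbonate | CC(C)(C)OC(=O)OC(=O)OC(C)(C)C | starting material
6 | (E)-4-{[(2,6-diisopropoxy-4-methoxyphenyl)methylidene]amino}butan-1-ol | COc1cc(OC(C)C)c(/C=N/CCCCO)c(OC(C)C)c1 | intermediate
7 | 4-{[(2,6-diisopropoxy-4-methoxyphenyl)methyl]amino}butan-1-ol | COc1cc(OC(C)C)c(CNCCCCO)c(OC(C)C)c1 | intermediate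
8 | tert-butyl N-[(2,6-diisopropoxy-4-methoxyphenyl)methyl]-N-(4-hydroxybutyl)carbamate | COc1cc(OC(C)C)c(CN(CCCCO)C(=O)OC(C)(C)C)c(OC(C)C)c1 | intermediate
9 | tert-butyl N-(4-chlorobutyl)-N-[(2,6-diisopropoxy-4-methoxyphenyl)methyl]carbamate | COc1cc(OC(C)C)c(CN(CCCCCl)C(=O)OC(C)(C)C)c(OC(C)C)c1 | intermediate
10 | (S)-benzylic organolithium of 9 (Li on the ArCH carbon, held by the Boc carbonyl and (+)-sparteine) | COc1cc(OC(C)C)c([C@H]([Li])N(CCCCCl)C(=O)OC(C)(C)C)c(OC(C)C)c1 | intermediate
11 | tert-butyl (2R)-2-(2,6-diisopropoxy-4-methoxyphenyl)piperidine-1-carboxylate | COc1cc(OC(C)C)c([C@H]2CCCCN2C(=O)OC(C)(C)C)c(OC(C)C)c1 | intermediate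
12 | (2R)-2-(2,6-diisopropoxy-4-methoxyphenyl)-1-methylpiperidine | COc1cc(OC(C)C)c([C@H]2CCCCN2C)c(OC(C)C)c1 | intermediate
13 | 5-methoxy-2-[(2R)-1-methylpiperidin-2-yl]benzene-1,3-diol | COc1cc(O)c([C@H]2CCCCN2C)c(O)c1 | intermediate
14 | acetic anhydride | CC(=O)OC(C)=O | starting material
15 | 1-{2,4-dihydroxy-6-methoxy-3-[(2R)-1-methylpiperidin-2-yl]phenyl}ethan-1-one | COc1cc(O)c([C@H]2CCCCN2C)c(O)c1C(C)=O | intermediate
16 | benzoyl chloride | O=C(Cl)c1ccccc1 | starting material
17 | trilithium salt of 15 (two lithium phenoxides, one lithium enolate) | COc1cc(O[Li])c([C@H]2CCCCN2C)c(O[Li])c1C(=C)O[Li] | intermediate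
18 | 1-{2,4-dihydroxy-6-methoxy-3-[(2R)-1-methylpiperidin-2-yl]phenyl}-3-phenylpropane-1,3-dione | COc1cc(O)c([C@H]2CCCCN2C)c(O)c1C(=O)CC(=O)c1ccccc1 | intermediate
19 | 7-hydroxy-5-methoxy-8-[(2R)-1-methylpiperidin-2-yl]-2-phenyl-4H-chromen-4-one | COc1cc(O)c([C@H]2CCCCN2C)c2oc(-c3ccccc3)cc(=O)c12 | target

**Count**
Total steps: 10. Longest linear sequence: 10 steps (1 to 19).

**Steps most likely to fail**

Step 5.
- Deprotonation may be slow, because the two ortho alkoxy groups crowd the Boc-bound base and hold the benzylic C–H bonds out of alignment with the ring π system.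
- Six-ring closure is slower than five-ring closure, which gives the organolithium time to epimerise.
- Coordination of lithium by an ortho oxygen may loosen the diamine and lower or reverse the facial bias.
- Surplus base may metalate ring A.
- The fallback uses auxiliary control instead of reagent control and still makes C2'–C3', now with C2' as the electrophile. It sets out from 3 and comes back at 12.
- Condensation of 3 with (S)-tert-butanesulfinamide and Ti(OEt)4 in THF should give the (S,E)-sulfinyl imine F1.
- The Grignard reagent 4-chlorobutylmagnesium bromide F2, made from 1-bromo-4-chlorobutane and Mg, is added in CH2Cl2 at −48 °C. Addition through the cyclic, magnesium-chelated chair transition state should give the (S at sulfur, R at carbon) sulfinamide F3.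
- KN(SiMe3)2 in THF closes N1'–C6' to the N-sulfinylpiperidine F4, and HCl in MeOH at 0 °C removes the auxiliary to give the secondary amine F5.
- Reductive methylation of F5 with aqueous formaldehyde and NaBH(OAc)3 gives 12.

Step 8.
- Acylative or Lewis-acid-induced opening of the C2'–N bond on the very electron-rich ring, followed by re-closure, would erode the enantiopurity.
- O-Acetylation may stall before the acyl shift, and a second C-acylation may occur.
- The fallback installs the ketone with a nucleophilic aryl metal under basic conditions on the protected ring. It sets out from 12 and comes back at 15, so the free aminoresorcinol 13 is never handled.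
- Directed ortho-metalation of 12 (n-BuLi, TMEDA, Et2O, 0 °C) at the ring C–H flanked by OMe and OiPr should give the aryllithium F6.
- F6 is acylated with N-methoxy-N-methylacetamide to the diisopropoxy acetophenone F7, and BCl3 in CH2Cl2 at −78 °C removes both isopropyl groups to give 15.

Step 10.
- Warm acid may allow reversible ionisation of the protonated C2'–N bond, assisted by the ortho OH, and so partial racemisation. Ring closure may also be incomplete at the mild temperature chosen.
- The fallback closes ring C by conjugate addition to an ynone at room temperature instead of by acidic dehydration. It sets out from 12 and comes back at 19.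
- The aryllithium F6, made as above, is acylated with N-methoxy-N-methyl-3-phenylprop-2-ynamide to the diisopropoxy ynone F8.
- BCl3 at −78 °C frees both phenols to give the dihydroxy ynone F9.
- K2CO3 in acetone at rt induces 6-endo-dig oxa-Michael addition of the OH next to ring D to the alkyne, giving 19.

Further compounds
F1 | step 5 | (S,E)-N-[(2,6-diisopropoxy-4-methoxyphenyl)methylidene]-2-methylpropane-2-sulfinamide | CC(C)(C)[S@](=O)/N=C/c1c(OC(C)C)cc(OC)cc1OC(C)C
F2 | step 5 | 4-chlorobutylmagnesium bromide | ClCCCC[Mg]Br
F3 | step 5 | (S)-N-[(1R)-5-chloro-1-(2,6-diisopropoxy-4-methoxyphenyl)pentyl]-2-methylpropane-2-sulfinamide | CC(C)(C)[S@](=O)N[C@H](CCCCCl)c1c(OC(C)C)cc(OC)cc1OC(C)C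
F4 | step 5 | (2R)-1-[(S)-tert-butylsulfinyl]-2-(2,6-diisopropoxy-4-methoxyphenyl)piperidine | CC(C)(C)[S@](=O)N1CCCC[C@@H]1c1c(OC(C)C)cc(OC)cc1OC(C)C
F5 | step 5 | (2R)-2-(2,6-diisopropoxy-4-methoxyphenyl)piperidine | COc1cc(OC(C)C)c([C@H]2CCCCN2)c(OC(C)C)c1
F6 | step 8 | {2,4-diisopropoxy-6-methoxy-3-[(2R)-1-methylpiperidin-2-yl]phenyl}lithium | COc1cc(OC(C)C)c([C@H]2CCCCN2C)c(OC(C)C)c1[Li]
F7 | step 8 | 1-{2,4-diisopropoxy-6-methoxy-3-[(2R)-1-methylpiperidin-2-yl]phenyl}ethan-1-one | COc1cc(OC(C)C)c([C@H]2CCCCN2C)c(OC(C)C)c1C(C)=O
F8 | step 10 | 1-{2,4-diisopropoxy-6-methoxy-3-[(2R)-1-methylpiperidin-2-yl]phenyl}-3-phenylprop-2-yn-1-one | COc1cc(OC(C)C)c([C@H]2CCCCN2C)c(OC(C)C)c1C(=O)C#Cc1ccccc1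
F9 | step 10 | 1-{2,4-dihydroxy-6-methoxy-3-[(2R)-1-methylpiperidin-2-yl]phenyl}-3-phenylprop-2-yn-1-one | COc1cc(O)c([C@H]2CCCCN2C)c(O)c1C(=O)C#Cc1ccccc1
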